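**Plan**

- Retrosynthesis: the lactone bond O1–C2 and the O-protecting groups are cut first. Ring A is then cut along C8a–C8, C6–C7 and C8a–C4a into a 4-substituted 3-ethoxycyclobutenone (C8a, C6, C5, C4a plus the C4 side chain) and a siloxyalkyne (C8, C7 plus the masked 3-phenylpropanoyl group). The four-membered ring is cut into a ketene and ethoxyacetylene.
- Enabling feature: ring A is a pentasubstituted benzene whose sequence O–C8a, acyl–C8, O–C7, H–C6, O–C5, alkyl–C4a is exactly what a vinylketene and an oxygen-substituted alkyne leave behind, so every ring A substituent arrives in place in one annulation.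
- Forward order: the C2–C3–C4 chain with its aryl group is made first as a glutaric hemiester, and the cyclobutenone is built on its acid arm. Ring A follows by benzannulation, the lactone ring closes on the only free phenol, and the remaining O-protecting groups come off last.
- Stereochemistry: C4 (S) is the only stereocenter. It is set by cinchona-catalysed methanolysis of the prochiral 3-arylglutaric anhydride and is never a reacting centre afterwards.

Key step: step 6

Assumption: the quinidine-derived sulfonamide catalyst is taken to open anhydride 2 to the (S)-hemiester; if its preference on this substrate is the opposite, the quinine-derived pseudoenantiomer is used and nothing else changes.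

Remark: ring atoms carry the chroman-2-one numbering of the target throughout; the descriptor at C4 switches between R and S along the route only because substituent priorities change, the spatial arrangement stays the same.

**Route**

Step 1
Reactants: 1 3-(4-methoxyphenyl)pentanedioic acid
Product: 2 4-(4-methoxyphenyl)oxane-2,6-dione (3-(4-methoxyphenyl)glutaric anhydride)
Conditions: Ac2O, reflux; evaporate; crystallise from toluene–hexane
Reagents that add atoms: none
Why: Cyclodehydration of a glutaric acid to its six-membered cyclic anhydride with acetic anhydride is routine for 3-arylglutaric acids and gives the prochiral substrate for desymmetrization.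

Step 2
Reactants: 2 4-(4-methoxyphenyl)oxane-2,6-dione
Product: 3 (3S)-5-methoxy-3-(4-methoxyphenyl)-5-oxopentanoic acid
Conditions: N-(9-deoxy-epi-quinidin-9-yl)-3,5-bis(trifluoromethyl)benzenesulfonamide (10 mol %), MeOH (10 equiv), MTBE, 20 °C; acid–base extraction
Reagents that add atoms: methanol, CO
Why: Cinchona-catalysed enantioselective alcoholysis (desymmetrization) of a prochiral 3-arylglutaric anhydride, in which the quinuclidine activates methanol as a general base while the sulfonamide N–H binds one of the two enantiotopic carbonyl groups, so that the hemiester carbon that becomes C4 is set as S by catalyst control.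

Step 3
Reactants: 3 (3S)-5-methoxy-3-(4-methoxyphenyl)-5-oxopentanoic acid; 4 ethoxyacetylene
Product: 7 methyl (3R)-3-(2-ethoxy-4-oxocyclobut-2-en-1-yl)-3-(4-methoxyphenyl)propanoate as both epimers at the ring carbon, via acid chloride 5 (not isolated), via ketene 6 (not isolated)
Conditions: (COCl)2, DMF (cat.), CH2Cl2, 0 → 20 °C, evaporate below 25 °C; then 4 (3 equiv), Et3N (1.3 equiv, slow addition), Et2O, 0 → 20 °C
Reagents that add atoms: none
Why: Dehydrochlorination of the acid chloride gives the monosubstituted ketene, which the electron-rich ynol ether traps in a regioselective [2+2] cycloaddition (ketene carbonyl carbon to the unsubstituted alkyne carbon), the established access to 4-substituted 3-ethoxycyclobutenones; the stereocenter is beta to the reacting carbonyl and untouched, and the new ring stereocenter is irrelevant because it becomes sp2 in step 6.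

Step 4
Reactants: 8 ethyl 2-oxo-4-phenylbutanoate
Product: 9 ethyl 2-(2-phenylethyl)-1,3-dioxolane-2-carboxylate
Conditions: Me3SiOCH2CH2OSiMe3 (1.5 equiv), Me3SiOTf (5 mol %), CH2Cl2, −78 → 0 °C; pyridine quench
Reagents that add atoms: 1,2-bis(trimethylsilyloxy)ethane, C[Si](C)(C)OCCO[Si](C)(C)C
Why: Noyori ketalization of the electrophilic ketone carbonyl under aprotic conditions is driven by formation of hexamethyldisiloxane and avoids ester exchange and self-condensation of the keto ester.

Step 5
Reactants: 9 ethyl 2-(2-phenylethyl)-1,3-dioxolane-2-carboxylate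
Product: 12 triisopropyl({[2-(2-phenylethyl)-1,3-dioxolan-2-yl]ethynyl}oxy)silane, via dibromo enolate 10 (not isolated), via lithium ynolate 11 (not isolated)
Conditions: CH2Br2, lithium 2,2,6,6-tetramethylpiperidide, THF, −78 °C; LiN(SiMe3)2; n-BuLi, −78 → 20 °C; then i-Pr3SiCl, −78 → 20 °C; filtration through Et3N-deactivated silica
Reagents that add atoms: dibromomethane, BrCBr; chlorotriisopropylsilane, CC(C)[Si](Cl)(C(C)C)C(C)C
Why: Kowalski ester homologation on a non-enolizable ester, in which dibromomethyllithium adds, the dibromo enolate undergoes bromine–lithium exchange and 1,2-shift to the lithium ynolate, and O-silylation with the bulky chlorosilane gives the siloxyalkyne; the dioxolane ties back the propargylic oxygens and should resist ionisation better than an acyclic ketal.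

Step 6
Reactants: 7 methyl (3R)-3-(2-ethoxy-4-oxocyclobut-2-en-1-yl)-3-(4-methoxyphenyl)propanoate; 12 triisopropyl({[2-(2-phenylethyl)-1,3-dioxolan-2-yl]ethynyl}oxy)silane
Product: 17 methyl (3S)-3-{6-ethoxy-2-hydroxy-3-[2-(2-phenylethyl)-1,3-dioxolan-2-yl]-4-(triisopropylsilyloxy)phenyl}-3-(4-methoxyphenyl)propanoate, via vinylketene 13 (not isolated), via vinylcyclobutenone 14 (not isolated), via dienylketene 15 (not isolated), via cyclohexadienone 16 (not isolated)
Conditions: 7 (1.0 equiv), 12 (1.5 equiv), toluene, 80 → 110 °C, sealed tube, Ar, base-washed glassware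
Reagents that add atoms: none
Why: Thermal four-electron electrocyclic opening of 7 gives vinylketene 13, whose ketene C=C adds the siloxyalkyne in a [2+2] cycloaddition that forms C8a–C8 and C6–C7 (vinylcyclobutenone 14); a second four-electron opening gives dienylketene 15, six-electron electrocyclization forms C8a–C4a (cyclohexadienone 16), and enolization delivers the phenol. The closest known reaction is the Danheiser benzannulation of cyclobutenones with siloxyalkynes to resorcinol monosilyl ethers; here the 3-ethoxy group supplies the third ring oxygen. Ring A, the only ring formed, closes by a thermal disrotatory six-electron electrocyclization of the dienylketene and not by an ionic exo or endo attack. No stereocenter is created: C4 lies outside the reacting pi system and is neither acidic nor ionisable under neutral thermal conditions, so its configuration is carried through, while the ring stereocenter of 7 is erased. The step needs regiocontrol in the ketene–alkyne addition, which the polarised ynol ether provides because its carbon remote from oxygen is the nucleophile and bonds to the ketene carbonyl carbon. It also needs outward rotation of the C4-bearing substituent on ring opening, which is sterically favoured and keeps the C4–H away from the ketene, so that a 1,5-hydrogen shift is avoided.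

Step 7
Reactants: 17 methyl (3S)-3-{6-ethoxy-2-hydroxy-3-[2-(2-phenylethyl)-1,3-dioxolan-2-yl]-4-(triisopropylsilyloxy)phenyl}-3-(4-methoxyphenyl)propanoate
Product: 19 (4S)-5-ethoxy-4-(4-methoxyphenyl)-8-(3-phenylpropanoyl)-7-(triisopropylsilyloxy)-3,4-dihydro-2H-chromen-2-one, via keto ester 18 (not isolated)
Conditions: TsOH·H2O (0.2 equiv), THF–H2O (10:1), 20 °C; then solvent exchange to toluene, 80 °C
Reagents that add atoms: water, O
Why: Acid-catalysed ketal hydrolysis frees the aryl ketone and acid-catalysed transesterification then closes the six-membered lactone with loss of methanol; only the C8a hydroxyl is free (C5 is an ethyl ether, C7 a silyl ether), so the lactone can form in one direction only.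

Step 8
Reactants: 19 (4S)-5-ethoxy-4-(4-methoxyphenyl)-8-(3-phenylpropanoyl)-7-(triisopropylsilyloxy)-3,4-dihydro-2H-chromen-2-one
Product: 20 (4S)-5-ethoxy-7-hydroxy-4-(4-methoxyphenyl)-8-(3-phenylpropanoyl)-3,4-dihydro-2H-chromen-2-one
Conditions: Bu4NF, AcOH (1:1), THF, 0 °C
Reagents that add atoms: none
Why: Fluoride cleavage of an aryl silyl ether, fast here because the departing phenoxide is stabilised by the ortho ketone, with acetic acid buffering so that the lactone is not opened.

Step 9
Reactants: 20 (4S)-5-ethoxy-7-hydroxy-4-(4-methoxyphenyl)-8-(3-phenylpropanoyl)-3,4-dihydro-2H-chromen-2-one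
Product: 21 (4S)-5,7-dihydroxy-4-(4-hydroxyphenyl)-8-(3-phenylpropanoyl)-3,4-dihydro-2H-chromen-2-one (CNP0383109.1)
Conditions: BBr3 (6 equiv), CH2Cl2, −78 → 20 °C; ice-water quench, no basic wash
Reagents that add atoms: none
Why: Lewis-acid dealkylation of the aryl methyl and aryl ethyl ethers through aryloxyboron intermediates should leave lactone, ketone and the doubly benzylic C4–H untouched, and the acidic, base-free work-up is chosen to prevent migration of the lactone to the newly freed C5 hydroxyl.

**Compound list**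

1 | 3-(4-methoxyphenyl)pentanedioic acid | COc1ccc(C(CC(=O)O)CC(=O)O)cc1 | starting material
2 | 4-(4-methoxyphenyl)oxane-2,6-dione | COc1ccc(C2CC(=O)OC(=O)C2)cc1 | intermediate
3 | (3S)-5-methoxy-3-(4-methoxyphenyl)-5-oxopentanoic acid | COC(=O)C[C@@H](c1ccc(OC)cc1)CC(=O)O | intermediate
4 | ethoxyacetylene | C#COCC | starting material
5 | methyl (3R)-5-chloro-3-(4-methoxyphenyl)-5-oxopentanoate | COC(=O)C[C@@H](c1ccc(OC)cc1)CC(=O)Cl | intermediate (not isolated)
6 | methyl (3R)-3-(4-methoxyphenyl)-5-oxopent-4-enoate (ketene) | COC(=O)C[C@@H](c1ccc(OC)cc1)C=C=O | intermediate (not isolated)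
7 | methyl (3R)-3-(2-ethoxy-4-oxocyclobut-2-en-1-yl)-3-(4-methoxyphenyl)propanoate, both epimers at the ring carbon (left undefined) | COC(=O)C[C@@H](c1ccc(OC)cc1)C1C(=O)C=C1OCC | intermediate
8 | ethyl 2-oxo-4-phenylbutanoate | CCOC(=O)C(=O)CCc1ccccc1 | starting material
9 | ethyl 2-(2-phenylethyl)-1,3-dioxolane-2-carboxylate | CCOC(=O)C1(CCc2ccccc2)OCCO1 | intermediate
10 | lithium 2,2-dibromo-1-[2-(2-phenylethyl)-1,3-dioxolan-2-yl]ethen-1-olate | [Li+].[O-]C(=C(Br)Br)C1(CCc2ccccc2)OCCO1 | intermediate (not isolated)
11 | lithium 2-[2-(2-phenylethyl)-1,3-dioxolan-2-yl]ethyn-1-olate | [Li+].[O-]C#CC1(CCc2ccccc2)OCCO1 | intermediate (not isolated)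
12 | triisopropyl({[2-(2-phenylethyl)-1,3-dioxolan-2-yl]ethynyl}oxy)silane | CC(C)[Si](OC#CC1(CCc2ccccc2)OCCO1)(C(C)C)C(C)C | intermediate
13 | methyl (3R,4Z)-5-ethoxy-3-(4-methoxyphenyl)-7-oxohepta-4,6-dienoate (vinylketene) | COC(=O)C[C@@H](c1ccc(OC)cc1)/C=C(OCC)/C=C=O | intermediate (not isolated)
14 | methyl (3R,4Z)-5-ethoxy-3-(4-methoxyphenyl)-5-{4-oxo-3-[2-(2-phenylethyl)-1,3-dioxolan-2-yl]-2-(triisopropylsilyloxy)cyclobut-2-en-1-yl}pent-4-enoate, ring carbon undefined | O=C1C(C2(CCc3ccccc3)OCCO2)=C(O[Si](C(C)C)(C(C)C)C(C)C)C1/C(OCC)=C/[C@@H](CC(=O)OC)c1ccc(OC)cc1 | intermediate (not isolated)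
15 | methyl (3R,4Z,6E)-5-ethoxy-3-(4-methoxyphenyl)-9-oxo-8-[2-(2-phenylethyl)-1,3-dioxolan-2-yl]-7-(triisopropylsilyloxy)nona-4,6,8-trienoate (dienylketene) | O=C=C(C1(CCc2ccccc2)OCCO1)/C(O[Si](C(C)C)(C(C)C)C(C)C)=C\C(OCC)=C\[C@@H](CC(=O)OC)c1ccc(OC)cc1 | intermediate (not isolated)
16 | methyl (3R)-3-{6-ethoxy-2-oxo-3-[2-(2-phenylethyl)-1,3-dioxolan-2-yl]-4-(triisopropylsilyloxy)cyclohexa-3,5-dien-1-yl}-3-(4-methoxyphenyl)propanoate, ring carbon undefined | O=C1C(C2(CCc3ccccc3)OCCO2)=C(O[Si](C(C)C)(C(C)C)C(C)C)C=C(OCC)C1[C@@H](CC(=O)OC)c1ccc(OC)cc1 | intermediate (not isolated)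
17 | methyl (3S)-3-{6-ethoxy-2-hydroxy-3-[2-(2-phenylethyl)-1,3-dioxolan-2-yl]-4-(triisopropylsilyloxy)phenyl}-3-(4-methoxyphenyl)propanoate | COC(=O)C[C@@H](c1ccc(OC)cc1)c1c(OCC)cc(O[Si](C(C)C)(C(C)C)C(C)C)c(C2(CCc3ccccc3)OCCO2)c1O | intermediate
18 | methyl (3S)-3-[6-ethoxy-2-hydroxy-3-(3-phenylpropanoyl)-4-(triisopropylsilyloxy)phenyl]-3-(4-methoxyphenyl)propanoate | COC(=O)C[C@@H](c1ccc(OC)cc1)c1c(OCC)cc(O[Si](C(C)C)(C(C)C)C(C)C)c(C(=O)CCc2ccccc2)c1O | intermediate (not isolated)
19 | (4S)-5-ethoxy-4-(4-methoxyphenyl)-8-(3-phenylpropanoyl)-7-(triisopropylsilyloxy)-3,4-dihydro-2H-chromen-2-one | O=C1C[C@@H](c2ccc(OC)cc2)c2c(OCC)cc(O[Si](C(C)C)(C(C)C)C(C)C)c(C(=O)CCc3ccccc3)c2O1 | intermediate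
20 | (4S)-5-ethoxy-7-hydroxy-4-(4-methoxyphenyl)-8-(3-phenylpropanoyl)-3,4-dihydro-2H-chromen-2-one | O=C1C[C@@H](c2ccc(OC)cc2)c2c(OCC)cc(O)c(C(=O)CCc3ccccc3)c2O1 | intermediate
21 | (4S)-5,7-dihydroxy-4-(4-hydroxyphenyl)-8-(3-phenylpropanoyl)-3,4-dihydro-2H-chromen-2-one | O=C1C[C@@H](c2ccc(O)cc2)c2c(O)cc(O)c(C(=O)CCc3ccccc3)c2O1 | target

**Step count and risks**

Total: 9 steps. Longest linear sequence: 7 steps (1, 2, 3, 6, 7, 8, 9); the siloxyalkyne branch has 2 steps (4, 5).

Steps most likely to fail:

Step 6. The donor-stabilised cyclobutenone may open only at temperatures at which the ynol ether rearranges or the propargylic ketal ionises, and the quaternary propargylic carbon may slow the ketene–alkyne addition so that the vinylketene is lost to self-condensation. The fallback replaces the ketal by a secondary silyl ether and restores the ketone by oxidation; it sets out from 8 (with 7 as before) and comes back at 18.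
- 8 is reduced (NaBH4, EtOH, −20 °C) to ethyl 2-hydroxy-4-phenylbutanoate F1 (racemic) and silylated (Et3SiCl, imidazole, CH2Cl2) to ethyl 4-phenyl-2-(triethylsilyloxy)butanoate F2.
- F2 is homologated and O-silylated by the procedure of step 5 to triethyl{[5-phenyl-1-(triisopropylsilyloxy)pent-1-yn-3-yl]oxy}silane F3.
- Heating F3 with 7 in toluene should give methyl (3S)-3-{6-ethoxy-2-hydroxy-3-[3-phenyl-1-(triethylsilyloxy)propyl]-4-(triisopropylsilyloxy)phenyl}-3-(4-methoxyphenyl)propanoate F4 as carbinol epimers.
- HF·pyridine in THF at 0 °C should remove only the triethylsilyl ether to give methyl (3S)-3-[6-ethoxy-2-hydroxy-3-(1-hydroxy-3-phenylpropyl)-4-(triisopropylsilyloxy)phenyl]-3-(4-methoxyphenyl)propanoate F5.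
- MnO2 in CH2Cl2 oxidises the benzylic alcohol to keto ester 18, which is lactonised to 19 under the second stage of step 7.

Step 5. The 1,2-shift of the oxygen-laden quaternary carbon in the carbenoid may be slow, so that protonation or alkylation of the enolate intermediates competes. The fallback delivers the oxygen to a preformed acetylide instead; it sets out from 9 and comes back at ynolate 11.
- i-Bu2AlH (toluene, −78 °C) reduces 9 to 2-(2-phenylethyl)-1,3-dioxolane-2-carbaldehyde F6.
- Ohira–Bestmann homologation (dimethyl (1-diazo-2-oxopropyl)phosphonate, K2CO3, MeOH) gives 2-ethynyl-2-(2-phenylethyl)-1,3-dioxolane F7.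
- Deprotonation with n-BuLi and oxidation of the lithium acetylide with t-BuOOLi (from t-BuOOH and LiN(SiMe3)2, THF, −78 → 0 °C) gives ynolate 11, which is silylated with i-Pr3SiCl to 12 as in step 5.

Step 3. The monosubstituted ketene may self-condense faster than the ynol ether captures it, and optical purity may erode through intramolecular exchange between the ester and acid chloride termini of 5. The fallback uses a keteniminium salt, which cannot dimerise in this way and needs no acid chloride; it sets out from 3 and comes back at 7.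
- 3 is coupled with dimethylamine (Me2NH·HCl, EDC·HCl, HOBt, i-Pr2NEt, CH2Cl2) to methyl (3S)-5-(dimethylamino)-3-(4-methoxyphenyl)-5-oxopentanoate F8.
- Tf2O and 2,4,6-collidine in CH2Cl2 convert F8 into [(3R)-5-methoxy-3-(4-methoxyphenyl)-5-oxopent-1-en-1-ylidene]dimethylammonium triflate F9.
- F9 should add 4 in a Ghosez-type [2+2] cycloaddition with the same regiochemistry to give {3-ethoxy-4-[(1R)-3-methoxy-1-(4-methoxyphenyl)-3-oxopropyl]cyclobut-2-en-1-ylidene}dimethylammonium triflate F10.
- Hydrolysis with aqueous NaHCO3 gives 7.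

Further compounds
F1 | step 6 | ethyl 2-hydroxy-4-phenylbutanoate (racemic) | CCOC(=O)C(O)CCc1ccccc1
F2 | step 6 | ethyl 4-phenyl-2-(triethylsilyloxy)butanoate (racemic) | CCOC(=O)C(O[Si](CC)(CC)CC)CCc1ccccc1
F3 | step 6 | triethyl{[5-phenyl-1-(triisopropylsilyloxy)pent-1-yn-3-yl]oxy}silane (racemic) | CC[Si](CC)(CC)OC(CCc1ccccc1)C#CO[Si](C(C)C)(C(C)C)C(C)C
F4 | step 6 | methyl (3S)-3-{6-ethoxy-2-hydroxy-3-[3-phenyl-1-(triethylsilyloxy)propyl]-4-(triisopropylsilyloxy)phenyl}-3-(4-methoxyphenyl)propanoate (carbinol epimers) | COC(=O)C[C@@H](c1ccc(OC)cc1)c1c(OCC)cc(O[Si](C(C)C)(C(C)C)C(C)C)c(C(O[Si](CC)(CC)CC)CCc2ccccc2)c1O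
F5 | step 6 | methyl (3S)-3-[6-ethoxy-2-hydroxy-3-(1-hydroxy-3-phenylpropyl)-4-(triisopropylsilyloxy)phenyl]-3-(4-methoxyphenyl)propanoate (carbinol epimers) | COC(=O)C[C@@H](c1ccc(OC)cc1)c1c(OCC)cc(O[Si](C(C)C)(C(C)C)C(C)C)c(C(O)CCc2ccccc2)c1O
F6 | step 5 | 2-(2-phenylethyl)-1,3-dioxolane-2-carbaldehyde | O=CC1(CCc2ccccc2)OCCO1
F7 | step 5 | 2-ethynyl-2-(2-phenylethyl)-1,3-dioxolane | C#CC1(CCc2ccccc2)OCCO1
F8 | step 3 | methyl (3S)-5-(dimethylamino)-3-(4-methoxyphenyl)-5-oxopentanoate | COC(=O)C[C@@H](c1ccc(OC)cc1)CC(=O)N(C)C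
F9 | step 3 | [(3R)-5-methoxy-3-(4-methoxyphenyl)-5-oxopent-1-en-1-ylidene]dimethylammonium triflate | COC(=O)C[C@@H](c1ccc(OC)cc1)C=C=[N+](C)C.[O-]S(=O)(=O)C(F)(F)F
F10 | step 3 | {3-ethoxy-4-[(1R)-3-methoxy-1-(4-methoxyphenyl)-3-oxopropyl]cyclobut-2-en-1-ylidene}dimethylammonium triflate (ring epimers) | COC(=O)C[C@@H](c1ccc(OC)cc1)C1C(=[N+](C)C)C=C1OCC.[O-]S(=O)(=O)C(F)(F)F
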